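**Plan**

- Enabling feature: C2 and C3 of the butane-1,4-dione chain each carry one aroyl group and one 4-hydroxybenzyl CH2 in a meso (2R,3S) array. The two benzylic CH2 carbons stand 1,4 to each other across C2–C3, so a sulfur atom between them gives a thiolane in which ring C3/C4 are chain C2/C3 and ring C2/C5 are the benzylic carbons.
- Retrosynthesis: the six phenols become benzyl ethers and the two benzylic C–H bonds become C–S bonds of a 2,5-diaryl-3,4-diaroylthiolane. The thiolane C2–C3 and C4–C5 bonds (target C2–CH2 and C3–CH2) are then cut together into a Z-1,2-diaroylethylene and a 1,3-diaryl thiocarbonyl ylide.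
- The enedione goes back to a 2,5-diarylfuran (two aryl–furyl bonds cut). The ylide goes back to an α-chloro α'-silyl sulfide, cut at S–CHCl into an α-silyl thiol and 4-(benzyloxy)benzaldehyde.
- Forward: two three-step branches give dipolarophile and dipole precursor. The only ring (thiolane) closes in the cycloaddition, sulfur is then excised, and hydrogenolysis frees the phenols.
- Stereochemistry: the Z geometry taken from the furan ring is carried suprafacially into cis-3,4 substituents on the thiolane, which is the meso relation of the target. The ring C2/C5 centres disappear with sulfur, and no absolute control is needed.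

Key step: step 7

Remark: the target is the meso (2R,3S ≡ 2S,3R) compound and therefore achiral, so only the relative configuration has to be set; mixtures at centres that are destroyed later are accepted.

**Route**

Step 1
Reactants: 1 4-bromoresorcinol
Product: 2 2,4-bis(benzyloxy)-1-bromobenzene
Conditions: BnBr (2.2 equiv), K2CO3, DMF, rt → 50 °C
Reagents that add atoms: benzyl bromide, BrCc1ccccc1
Why: Williamson ether synthesis on both phenoxides, with the aryl bromide inert under these SN2 conditions.

Step 2
Reactants: 2 2,4-bis(benzyloxy)-1-bromobenzene (2.1 equiv); 3 2,5-bis(tributylstannyl)furan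
Product: 4 2,5-bis[2,4-bis(benzyloxy)phenyl]furan
Conditions: Pd(PPh3)4 (cat.), 1,4-dioxane, 100 °C
Reagents that add atoms: none
Why: twofold Stille coupling, a standard entry to 2,5-diarylfurans, because 2-furylstannanes transmetallate readily and benzyl ethers are spectators.

Step 3
Reactants: 4 2,5-bis[2,4-bis(benzyloxy)phenyl]furan
Product: 6 (Z)-1,4-bis[2,4-bis(benzyloxy)phenyl]but-2-ene-1,4-dione, via furan 2,5-endoperoxide 5 (not isolated)
Conditions: O2, methylene blue (cat.), red light (λ > 600 nm), CH2Cl2, −78 °C; then Me2S, −78 → 0 °C, dark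
Reagents that add atoms: dioxygen, O=O
Why: [4+2] cycloaddition of singlet oxygen to the furan diene and reduction of the endoperoxide by Me2S should unmask the cis-enedione, its Z geometry being that of the former ring C3=C4 bond; red light and dark work-up avoid photoisomerisation to E.

Step 4
Reactants: 7 4-(benzyloxy)benzyl chloride
Product: 9 [4-(benzyloxy)phenyl]methanethiol, via isothiouronium chloride 8 (not isolated)
Conditions: thiourea, EtOH, reflux; then aq NaOH, reflux, N2; dil. HCl
Reagents that add atoms: thiourea, NC(N)=S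
Why: SN2 S-alkylation of thiourea followed by alkaline hydrolysis of the isothiouronium salt is the standard thiol synthesis that avoids over-alkylation to the sulfide.

Step 5
Reactants: 9 [4-(benzyloxy)phenyl]methanethiol
Product: 12 rac-[4-(benzyloxy)phenyl](trimethylsilyl)methanethiol, via S-silyl thioether 10 (not isolated), via lithium α-silyl thiolate 11 (not isolated)
Conditions: n-BuLi (1.0 equiv), THF, −78 °C; Me3SiCl, → 0 °C; t-BuLi (1.1 equiv), −78 → −30 °C; aq NH4Cl
Reagents that add atoms: chlorotrimethylsilane, C[Si](C)(C)Cl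
Why: S-silylation and then benzylic deprotonation should trigger the anionic 1,2-silyl shift from sulfur to carbon (thia-retro-Brook rearrangement), driven by thiolate formation; the new stereocentre is racemic, which does not matter because it becomes sp2 in step 7.

Step 6
Reactants: 12 rac-[4-(benzyloxy)phenyl](trimethylsilyl)methanethiol; 13 4-(benzyloxy)benzaldehyde
Product: 15 [4-(benzyloxy)phenyl](chloro)methyl [4-(benzyloxy)phenyl](trimethylsilyl)methyl sulfide (diastereomer mixture), via hemithioacetal 14 (not isolated)
Conditions: dry HCl (g), anhydrous CaCl2, CH2Cl2, −20 → 0 °C; filter, evaporate (toluene chase), use crude at once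
Reagents that add atoms: hydrogen chloride, Cl
Why: α-chloroalkylation of a thiol by an aldehyde and HCl (hemithioacetal, sulfur-assisted ionisation, chloride capture) is the classical condensation route to α-chloro sulfides, and it places chlorine only on the aldehyde-derived carbon with the C–Si bond untouched; the second stereocentre is uncontrolled and irrelevant.

Step 7
Reactants: 6 (Z)-1,4-bis[2,4-bis(benzyloxy)phenyl]but-2-ene-1,4-dione; 15 [4-(benzyloxy)phenyl](chloro)methyl [4-(benzyloxy)phenyl](trimethylsilyl)methyl sulfide (1.5–2 equiv)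
Product: 17 3,4-cis-3,4-bis[2,4-bis(benzyloxy)benzoyl]-2,5-bis[4-(benzyloxy)phenyl]thiolane (C2/C5 mixture), via thiocarbonyl ylide 16 (not isolated)
Conditions: anhydrous CsF (excess), MeCN (CH2Cl2 co-solvent), 0 °C → rt, dark, slow addition of 15 to 6 + CsF
Reagents that add atoms: none
Why: Proposed new method: desilylation of 15 by fluoride, with loss of chloride from the other benzylic carbon (eased by its 4-benzyloxyphenyl group), is a 1,3-elimination across sulfur that should release ylide 16, an allyl-anion-type 4π dipole, which should add to the acyl-activated C=C of 6 in one suprafacial [π4s+π2s] event; the closest known reaction type is the CsF-induced generation of the parent and monosubstituted thiocarbonyl ylides from chloromethyl (trimethylsilyl)methyl sulfides and their stereospecific [3+2] addition to maleates, fumarates and enones, which has not been shown for a 1,3-diaryl ylide. The thiolane ring closes by an intermolecular 1,3-dipolar cycloaddition in which both new C–C bonds (ring C2–C3 and C4–C5) form together. Ring C3 and C4 take their cis relation from the Z geometry of 6, which a concerted addition copies unchanged, whereas C2 and C5 depend on ylide shape and endo/exo approach, are not controlled and need not be, since both become CH2 in step 8. The step needs stereospecificity (no Z→E isomerisation of 6, no stepwise zwitterion) and capture of 16 by C=C faster than its electrocyclisation to a thiirane or addition to C=O; acid-free crude 15, darkness, low temperature and slow addition into an excess concentration of the doubly activated, lowest-LUMO alkene are meant to secure this.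

Step 8
Reactants: 17 3,4-cis-3,4-bis[2,4-bis(benzyloxy)benzoyl]-2,5-bis[4-(benzyloxy)phenyl]thiolane
Product: 18 meso-(2R,3S)-2,3-bis[4-(benzyloxy)benzyl]-1,4-bis[2,4-bis(benzyloxy)phenyl]butane-1,4-dione
Conditions: Raney Ni (W-2, washed neutral, deactivated in refluxing acetone), acetone/THF, rt
Reagents that add atoms: none
Why: Raney nickel desulfurization (hydrogenolysis of the two activated benzylic C–S bonds) turns ring C2 and C5 into CH2 groups and leaves the cis-related centres untouched, so the cis-thiolane maps onto the meso diketone; acetone-deactivated, neutral nickel is chosen to spare the aryl ketones and the α-stereocentres.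

Step 9
Reactants: 18 meso-(2R,3S)-2,3-bis[4-(benzyloxy)benzyl]-1,4-bis[2,4-bis(benzyloxy)phenyl]butane-1,4-dione
Product: 19 meso-(2R,3S)-1,4-bis(2,4-dihydroxyphenyl)-2,3-bis(4-hydroxybenzyl)butane-1,4-dione (CNP0406969.1)
Conditions: H2 (1 atm), 10% Pd/C, EtOAc/MeOH, rt (on chromatographed, sulfur-free 18)
Reagents that add atoms: none
Why: catalytic hydrogenolysis of the six aryl benzyl ethers under neutral conditions avoids enolisation (epimerisation to the rac diastereomer) and acid-induced Paal–Knorr furan formation, and electron-rich aryl ketones should resist reduction at 1 atm.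

**Compound list**

1 | 4-bromoresorcinol | Oc1ccc(Br)c(O)c1 | starting material
2 | 2,4-bis(benzyloxy)-1-bromobenzene | Brc1ccc(OCc2ccccc2)cc1OCc1ccccc1 | intermediate
3 | 2,5-bis(tributylstannyl)furan | CCCC[Sn](CCCC)(CCCC)c1ccc(o1)[Sn](CCCC)(CCCC)CCCC | starting material
4 | 2,5-bis[2,4-bis(benzyloxy)phenyl]furan | c1cc(-c2ccc(OCc3ccccc3)cc2OCc2ccccc2)oc1-c1ccc(OCc2ccccc2)cc1OCc1ccccc1 | intermediate
5 | 1,4-bis[2,4-bis(benzyloxy)phenyl]-2,3,7-trioxabicyclo[2.2.1]hept-5-ene (meso furan 2,5-endoperoxide) | O1O[C@@]2(c3ccc(OCc4ccccc4)cc3OCc3ccccc3)C=C[C@]1(c1ccc(OCc3ccccc3)cc1OCc1ccccc1)O2 | intermediate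
6 | (Z)-1,4-bis[2,4-bis(benzyloxy)phenyl]but-2-ene-1,4-dione | O=C(c1ccc(OCc2ccccc2)cc1OCc1ccccc1)/C=C\C(=O)c1ccc(OCc2ccccc2)cc1OCc1ccccc1 | intermediate
7 | 4-(benzyloxy)benzyl chloride | ClCc1ccc(OCc2ccccc2)cc1 | starting material
8 | S-[4-(benzyloxy)benzyl]isothiouronium chloride | NC(=[NH2+])SCc1ccc(OCc2ccccc2)cc1.[Cl-] | intermediate
9 | [4-(benzyloxy)phenyl]methanethiol | SCc1ccc(OCc2ccccc2)cc1 | intermediate
10 | {[4-(benzyloxy)benzyl]sulfanyl}trimethylsilane (S-silyl thioether) | C[Si](C)(C)SCc1ccc(OCc2ccccc2)cc1 | intermediate
11 | lithium [4-(benzyloxy)phenyl](trimethylsilyl)methanethiolate (racemic) | C[Si](C)(C)C([S-])c1ccc(OCc2ccccc2)cc1.[Li+] | intermediate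
12 | rac-[4-(benzyloxy)phenyl](trimethylsilyl)methanethiol | C[Si](C)(C)C(S)c1ccc(OCc2ccccc2)cc1 | intermediate
13 | 4-(benzyloxy)benzaldehyde | O=Cc1ccc(OCc2ccccc2)cc1 | starting material
14 | [4-(benzyloxy)phenyl](hydroxy)methyl [4-(benzyloxy)phenyl](trimethylsilyl)methyl sulfide (hemithioacetal, diastereomer mixture) | C[Si](C)(C)C(SC(O)c1ccc(OCc2ccccc2)cc1)c1ccc(OCc2ccccc2)cc1 | intermediate
15 | [4-(benzyloxy)phenyl](chloro)methyl [4-(benzyloxy)phenyl](trimethylsilyl)methyl sulfide (diastereomer mixture) | C[Si](C)(C)C(SC(Cl)c1ccc(OCc2ccccc2)cc1)c1ccc(OCc2ccccc2)cc1 | intermediate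
16 | 1,3-bis[4-(benzyloxy)phenyl] thiocarbonyl ylide (geometry not defined) | [CH-](c1ccc(OCc2ccccc2)cc1)[S+]=Cc1ccc(OCc2ccccc2)cc1 | intermediate
17 | 3,4-cis-3,4-bis[2,4-bis(benzyloxy)benzoyl]-2,5-bis[4-(benzyloxy)phenyl]thiolane (C2/C5 not defined) | S1C(c2ccc(OCc3ccccc3)cc2)[C@@H](C(=O)c2ccc(OCc3ccccc3)cc2OCc2ccccc2)[C@@H](C(=O)c2ccc(OCc3ccccc3)cc2OCc2ccccc2)C1c1ccc(OCc2ccccc2)cc1 | intermediate
18 | meso-(2R,3S)-2,3-bis[4-(benzyloxy)benzyl]-1,4-bis[2,4-bis(benzyloxy)phenyl]butane-1,4-dione | O=C(c1ccc(OCc2ccccc2)cc1OCc1ccccc1)[C@@H](Cc1ccc(OCc2ccccc2)cc1)[C@@H](Cc1ccc(OCc2ccccc2)cc1)C(=O)c1ccc(OCc2ccccc2)cc1OCc1ccccc1 | intermediate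
19 | meso-(2R,3S)-1,4-bis(2,4-dihydroxyphenyl)-2,3-bis(4-hydroxybenzyl)butane-1,4-dione | O=C(c1ccc(O)cc1O)[C@@H](Cc1ccc(O)cc1)[C@@H](Cc1ccc(O)cc1)C(=O)c1ccc(O)cc1O | target

**Step count**

Total steps: 9. Longest linear sequence: 6 steps (steps 1–3 or steps 4–6, then steps 7–9).

**Steps most likely to fail**

Step 7. The ylide may close to a thiirane or be protonated before it is trapped. The Z-enedione may isomerise to E under fluoride, trace acid or light, or the addition may turn stepwise. Each of these processes erodes the cis relation or the conversion. The fallback uses known enolate chemistry and sets out from 6. The C=C bond would be reduced with zinc dust in acetic acid to 1,4-bis[2,4-bis(benzyloxy)phenyl]butane-1,4-dione F1. Enolisation with LiHMDS (THF, −78 °C) and C-alkylation with 7 would give rac-2-[4-(benzyloxy)benzyl]-1,4-bis[2,4-bis(benzyloxy)phenyl]butane-1,4-dione F2. A second LiHMDS/7 cycle at the remaining CH2 would give 18 together with rac-(2R,3R)-2,3-bis[4-(benzyloxy)benzyl]-1,4-bis[2,4-bis(benzyloxy)phenyl]butane-1,4-dione F3. Compound 18 would be separated by crystallisation, and F3 returned to the meso/rac equilibrium with DBU and separated again. The path comes back to the route at 18, so steps 7 and 8 are bypassed.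

Step 6. The condensation may stall at the hemithioacetal or drift to the dithioacetal, and the ionisable α-chloro sulfide may hydrolyse on handling. The fallback sets out from 12 and moves the introduction of chlorine to an oxidative C–H chlorination. S-Benzylation of 12 with 7 (K2CO3, DMF, rt) would give 4-(benzyloxy)benzyl [4-(benzyloxy)phenyl](trimethylsilyl)methyl sulfide F4. α-Chlorination with N-chlorosuccinimide (CH2Cl2, 0 °C; chlorosulfonium, thionium, chloride return) at the unsilylated, less hindered benzylic CH2 would then give 15. Succinimide is filtered off, and the path comes back to the route at 15.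

Step 8. Over-reduction of the aryl ketones may occur on the nickel surface. Dehydrogenation–rehydrogenation or residual base may also scramble the two α-stereocentres, which would lose the meso relation. The fallback replaces the surface hydrogenolysis by a homogeneous radical-chain desulfurization with Bu3SnH (excess) and AIBN in toluene at reflux. This is known for benzylic sulfides and leaves ketones and benzyl ethers alone. It sets out from 17 and comes back to the route at 18 (new compounds: none F0).

**Further compounds**

F1 | step 7 | 1,4-bis[2,4-bis(benzyloxy)phenyl]butane-1,4-dione | O=C(CCC(=O)c1ccc(OCc2ccccc2)cc1OCc1ccccc1)c1ccc(OCc2ccccc2)cc1OCc1ccccc1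
F2 | step 7 | rac-2-[4-(benzyloxy)benzyl]-1,4-bis[2,4-bis(benzyloxy)phenyl]butane-1,4-dione | O=C(CC(Cc1ccc(OCc2ccccc2)cc1)C(=O)c1ccc(OCc2ccccc2)cc1OCc1ccccc1)c1ccc(OCc2ccccc2)cc1OCc1ccccc1
F3 | step 7 | rac-(2R,3R)-2,3-bis[4-(benzyloxy)benzyl]-1,4-bis[2,4-bis(benzyloxy)phenyl]butane-1,4-dione (one enantiomer drawn) | O=C(c1ccc(OCc2ccccc2)cc1OCc1ccccc1)[C@@H](Cc1ccc(OCc2ccccc2)cc1)[C@H](Cc1ccc(OCc2ccccc2)cc1)C(=O)c1ccc(OCc2ccccc2)cc1OCc1ccccc1
F4 | step 6 | 4-(benzyloxy)benzyl [4-(benzyloxy)phenyl](trimethylsilyl)methyl sulfide (racemic) | C[Si](C)(C)C(SCc1ccc(OCc2ccccc2)cc1)c1ccc(OCc2ccccc2)cc1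
F0 | step 8 | none | none
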